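The O1–C7a aryl–oxygen bond of the styryl-bearing dihydrobenzofuran (DHB-1) is the disconnection on which the route rests. The formyl group on C5 lies para to the fluorine-bearing C7a of the benzo ring, so the alkoxide on C2 can displace fluoride by nucleophilic aromatic substitution. This closes ring DHB-1 in one operation and leaves C2 and C3 untouched; the formyl carbon then becomes the stilbene carbon. The precursor is a (1S,2S)-1,2,2-triarylethanol: 4-methoxyphenyl on the carbinol carbon and, on the adjacent carbon, a 2-fluoro-5-formylphenyl ring and the preformed, enantiopure central dihydrobenzofuran (DHB-2), all phenols as methyl ethers.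

Key step: step 13

Remark on the chemistry: "trans" in the name is taken to mean the E-stilbene; both dihydrobenzofurans are 2,3-trans, (2S,3S) and (2'S,3'S), as the target SMILES encodes.
Abbreviation: DHB-2-yl = (2S,3S)-3-(3,5-dimethoxyphenyl)-6-methoxy-2-(4-methoxyphenyl)-2,3-dihydro-1-benzofuran-4-yl.

Step 1
Reactants: 1 1,3-dibromo-5-methoxybenzene
Product: 3 2,6-dibromo-4-methoxybenzaldehyde, via (2,6-dibromo-4-methoxyphenyl)lithium 2 (not isolated)
Conditions: LiN(iPr)2, THF, −78 °C; DMF; H2O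
Reagents that add atoms: N,N-dimethylformamide, CN(C)C=O
Why: Halogen-directed ortho-lithiation and formylation, in which the ring hydrogen flanked by both bromines is the most acidic, the aryllithium is stable at −78 °C and DMF traps it as the aldehyde, leaving two equivalent bromines.

Step 2
Reactants: 3 2,6-dibromo-4-methoxybenzaldehyde; 4 3,5-dimethoxybenzyl bromide
Product: 6 trans-2-(2,6-dibromo-4-methoxyphenyl)-3-(3,5-dimethoxyphenyl)oxirane (racemic), via 1-(3,5-dimethoxybenzyl)tetrahydrothiophenium bromide 5 (not isolated)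
Conditions: tetrahydrothiophene (1 equiv), KOH, MeCN/H2O (9:1), 25 °C
Reagents that add atoms: none
Why: Corey–Chaykovsky epoxidation, in which the sulfonium salt formed in situ is deprotonated to a semi-stabilised ylide that adds to the non-enolisable aldehyde and closes mainly to the trans epoxide, whose racemic stereocentres are erased in step 3.

Step 3
Reactants: 6 trans-2-(2,6-dibromo-4-methoxyphenyl)-3-(3,5-dimethoxyphenyl)oxirane
Product: 7 2-(2,6-dibromo-4-methoxyphenyl)-2-(3,5-dimethoxyphenyl)acetaldehyde (racemic)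
Conditions: BF3·OEt2 (0.2 equiv), CH2Cl2, −40 → 0 °C
Reagents that add atoms: none
Why: Meinwald rearrangement, in which Lewis-acid opening of the stilbene oxide is followed by a 1,2-aryl shift, migration of either aryl giving the same diarylacetaldehyde, whose labile α-centre is of no consequence.

Step 4
Reactants: 7 2-(2,6-dibromo-4-methoxyphenyl)-2-(3,5-dimethoxyphenyl)acetaldehyde; 8 4-methoxyphenylmagnesium bromide
Product: 9 2-(2,6-dibromo-4-methoxyphenyl)-2-(3,5-dimethoxyphenyl)-1-(4-methoxyphenyl)ethan-1-ol (mixture of racemic diastereomers)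
Conditions: LaCl3·2LiCl (1 equiv), THF, −78 → 0 °C; H2O
Reagents that add atoms: none
Why: Grignard 1,2-addition to the aldehyde, with the lanthanum salt suppressing enolisation of the acidic α,α-diaryl aldehyde and the low temperature sparing the aryl bromides, no selectivity being needed because both centres are reset in steps 5 and 6.

Step 5
Reactants: 9 2-(2,6-dibromo-4-methoxyphenyl)-2-(3,5-dimethoxyphenyl)-1-(4-methoxyphenyl)ethan-1-ol
Product: 10 2-(2,6-dibromo-4-methoxyphenyl)-2-(3,5-dimethoxyphenyl)-1-(4-methoxyphenyl)ethan-1-one (racemic)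
Conditions: Dess–Martin periodinane, CH2Cl2, 25 °C
Reagents that add atoms: none
Why: Dess–Martin oxidation of the secondary benzylic alcohol to the ketone under neutral conditions that leave aryl bromides and methyl ethers untouched, the α-centre staying racemic as intended for step 6.

Step 6
Reactants: 10 2-(2,6-dibromo-4-methoxyphenyl)-2-(3,5-dimethoxyphenyl)-1-(4-methoxyphenyl)ethan-1-one
Product: 11 (1S,2S)-2-(2,6-dibromo-4-methoxyphenyl)-2-(3,5-dimethoxyphenyl)-1-(4-methoxyphenyl)ethan-1-ol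
Conditions: RuCl[(S,S)-TsDPEN](p-cymene) (3 mol%), HCO2H/Et3N (1:1), DMF, 40 °C
Reagents that add atoms: none
Why: Noyori–Ikariya asymmetric transfer hydrogenation run as a dynamic kinetic resolution, in which C2 epimerises through the enol, the (S,S) catalyst sets C1 as S by its usual facial control of aryl ketones, and hydride enters anti to the di-ortho-brominated aryl ring (both the bulkiest and the most electron-poor α-substituent, Felkin–Anh), so that the 2S epimer is drained.

Step 7
Reactants: 11 (1S,2S)-2-(2,6-dibromo-4-methoxyphenyl)-2-(3,5-dimethoxyphenyl)-1-(4-methoxyphenyl)ethan-1-ol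
Product: 12 (2S,3S)-4-bromo-3-(3,5-dimethoxyphenyl)-6-methoxy-2-(4-methoxyphenyl)-2,3-dihydro-1-benzofuran
Conditions: CuI (10 mol%), 3,4,7,8-tetramethyl-1,10-phenanthroline (20 mol%), Cs2CO3, toluene, 100 °C
Reagents that add atoms: none
Why: Ullmann-type copper-catalysed intramolecular O-arylation closing the five-membered ring of DHB-2, in which the two ortho bromines are equivalent so that either gives the same product and the other remains as the C4' handle, and no bond to C1 or C2 is broken, so the (1S,2S) alcohol becomes the (2S,3S) trans ring.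

Step 8
Reactants: 13 3-bromo-4-fluorobenzaldehyde
Product: 14 2-(3-bromo-4-fluorophenyl)-1,3-dioxolane
Conditions: HOCH2CH2OH, TsOH·H2O (cat.), toluene, reflux (Dean–Stark)
Reagents that add atoms: ethylene glycol, OCCO
Why: Acid-catalysed acetalisation with azeotropic removal of water masks the aldehyde as a dioxolane that is inert to enolates, bases and transfer hydrogenation and does not activate the C–F bond.

Step 9
Reactants: 14 2-(3-bromo-4-fluorophenyl)-1,3-dioxolane; 15 4'-methoxyacetophenone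
Product: 16 2-[5-(1,3-dioxolan-2-yl)-2-fluorophenyl]-1-(4-methoxyphenyl)ethan-1-one
Conditions: Pd(OAc)2 (2 mol%), Xantphos (3 mol%), K3PO4, toluene, 80 °C
Reagents that add atoms: none
Why: Palladium-catalysed ketone α-arylation (Buchwald–Hartwig type) in which the enolate couples at the C–Br bond, the wide-bite-angle ligand and a slight excess of ketone favour mono-arylation, and the acetal keeps the aldehyde and the unactivated C–F bond out of reach of the enolate.

Step 10
Reactants: 16 2-[5-(1,3-dioxolan-2-yl)-2-fluorophenyl]-1-(4-methoxyphenyl)ethan-1-one; 12 (2S,3S)-4-bromo-3-(3,5-dimethoxyphenyl)-6-methoxy-2-(4-methoxyphenyl)-2,3-dihydro-1-benzofuran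
Product: 17 2-(DHB-2-yl)-2-[5-(1,3-dioxolan-2-yl)-2-fluorophenyl]-1-(4-methoxyphenyl)ethan-1-one (both C2 epimers)
Conditions: Pd(OAc)2 (5 mol%), P(tBu)3·HBF4 (10 mol%), Cs2CO3, toluene, 100 °C
Reagents that add atoms: none
Why: Second palladium-catalysed α-arylation, in which the more acidic deoxybenzoin enolate couples with the hindered aryl bromide under a bulky trialkylphosphine, the acetal keeps C–F unactivated so that the enolate oxygen cannot close a benzofuran, and the new C2 centre forms as two interconverting epimers that are resolved in step 11.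

Step 11
Reactants: 17 2-(DHB-2-yl)-2-[5-(1,3-dioxolan-2-yl)-2-fluorophenyl]-1-(4-methoxyphenyl)ethan-1-one
Product: 18 (1S,2S)-2-(DHB-2-yl)-2-[5-(1,3-dioxolan-2-yl)-2-fluorophenyl]-1-(4-methoxyphenyl)ethan-1-ol
Conditions: RuCl[(S,S)-TsDPEN](p-cymene) (5 mol%), HCO2H/Et3N (1:1), DMF, 40 °C
Reagents that add atoms: none
Why: Noyori–Ikariya asymmetric transfer hydrogenation run as a dynamic kinetic resolution, in which the C2 epimers interconvert through the enol, the (S,S) catalyst sets C1 as S by its usual facial control of aryl ketones, and C2 should emerge as S because the epimer that places the more electron-poor 2-fluoroaryl ring anti to the incoming hydride (polar Felkin–Anh arrangement) is reduced faster, the acetal and the aryl fluoride being inert to the ruthenium hydride.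

Step 12
Reactants: 18 (1S,2S)-2-(DHB-2-yl)-2-[5-(1,3-dioxolan-2-yl)-2-fluorophenyl]-1-(4-methoxyphenyl)ethan-1-ol
Product: 19 (1S,2S)-2-(DHB-2-yl)-2-(2-fluoro-5-formylphenyl)-1-(4-methoxyphenyl)ethan-1-ol
Conditions: PPTS (0.2 equiv), THF/H2O (4:1), 50 °C
Reagents that add atoms: water, O
Why: Acid-catalysed acetal hydrolysis with a weak acid that cleaves the aryl dioxolane without ionising the 4-methoxybenzylic carbinol or the benzylic ether of DHB-2, so both centres of the ethanol unit are retained.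

Step 13
Reactants: 19 (1S,2S)-2-(DHB-2-yl)-2-(2-fluoro-5-formylphenyl)-1-(4-methoxyphenyl)ethan-1-ol
Product: 20 (2S,3S)-3-(DHB-2-yl)-2-(4-methoxyphenyl)-2,3-dihydro-1-benzofuran-5-carbaldehyde
Conditions: KOtBu (1.1 equiv), THF, −20 → 20 °C
Reagents that add atoms: none
Why: Deprotonation gives the C2 potassium alkoxide, which adds to the fluorine-bearing C7a of the neighbouring ring to form a Meisenheimer adduct whose charge is delocalised into the formyl group at C5, para to the site of attack; loss of fluoride then restores aromaticity and forms O1–C7a. The closest known reaction type is intramolecular nucleophilic aromatic substitution (SNAr) etherification of alkoxides on 4-fluorobenzaldehyde-type arenes. Ring DHB-1 closes in a 5-exo-trig mode. No stereocentre is created: no bond to C2 or C3 is broken, so the (1S,2S) alcohol is carried over into the (2S,3S) trans ring. The step needs attack at C–F to win over addition or hydride transfer to the aldehyde and over retro-addition of the alkoxide; the five-membered intramolecular trajectory, the para-formyl activation, the irreversible loss of fluoride and the low temperature should secure this, and the other rings carry no leaving group.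

Step 14
Reactants: 20 (2S,3S)-3-(DHB-2-yl)-2-(4-methoxyphenyl)-2,3-dihydro-1-benzofuran-5-carbaldehyde; 21 diethyl 3,5-dimethoxybenzylphosphonate
Product: 22 (2S,3S)-5-[(E)-2-(3,5-dimethoxyphenyl)ethenyl]-3-(DHB-2-yl)-2-(4-methoxyphenyl)-2,3-dihydro-1-benzofuran
Conditions: KOtBu, THF, 0 → 25 °C
Reagents that add atoms: none
Why: Horner–Wadsworth–Emmons olefination in which the semi-stabilised benzylic phosphonate anion adds to the aryl aldehyde and eliminates diethyl phosphate to give the E-stilbene, the four stereocentres carrying no acidic hydrogen.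

Step 15
Reactants: 22 (2S,3S)-5-[(E)-2-(3,5-dimethoxyphenyl)ethenyl]-3-(DHB-2-yl)-2-(4-methoxyphenyl)-2,3-dihydro-1-benzofuran
Product: 23 trans-diptoindonesin B
Conditions: BBr3 (excess), CH2Cl2, −78 → 0 °C; H2O
Reagents that add atoms: none
Why: Lewis-acid ether cleavage (global O-demethylation) in which bromide attacks each boron-activated methyl group at low temperature, a standard way to unmask polyphenolic stilbene oligomers, the stereocentres and the E-alkene taking no part.

Compound list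
1 | 1,3-dibromo-5-methoxybenzene | COc1cc(Br)cc(Br)c1 | starting material
2 | (2,6-dibromo-4-methoxyphenyl)lithium | COc1cc(Br)c([Li])c(Br)c1 | intermediate
3 | 2,6-dibromo-4-methoxybenzaldehyde | COc1cc(Br)c(C=O)c(Br)c1 | intermediate
4 | 3,5-dimethoxybenzyl bromide | COc1cc(CBr)cc(OC)c1 | starting material
5 | 1-(3,5-dimethoxybenzyl)tetrahydrothiophenium bromide | COc1cc(C[S+]2CCCC2)cc(OC)c1.[Br-] | intermediate
6 | trans-2-(2,6-dibromo-4-methoxyphenyl)-3-(3,5-dimethoxyphenyl)oxirane, racemic (one enantiomer drawn) | COc1cc(Br)c([C@@H]2O[C@H]2c2cc(OC)cc(OC)c2)c(Br)c1 | intermediate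
7 | 2-(2,6-dibromo-4-methoxyphenyl)-2-(3,5-dimethoxyphenyl)acetaldehyde, racemic | COc1cc(Br)c(C(C=O)c2cc(OC)cc(OC)c2)c(Br)c1 | intermediate
8 | 4-methoxyphenylmagnesium bromide | COc1ccc([Mg]Br)cc1 | starting material
9 | 2-(2,6-dibromo-4-methoxyphenyl)-2-(3,5-dimethoxyphenyl)-1-(4-methoxyphenyl)ethan-1-ol, racemic diastereomer mixture | COc1ccc(C(O)C(c2cc(OC)cc(OC)c2)c2c(Br)cc(OC)cc2Br)cc1 | intermediate
10 | 2-(2,6-dibromo-4-methoxyphenyl)-2-(3,5-dimethoxyphenyl)-1-(4-methoxyphenyl)ethan-1-one, racemic | COc1ccc(C(=O)C(c2cc(OC)cc(OC)c2)c2c(Br)cc(OC)cc2Br)cc1 | intermediate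
11 | (1S,2S)-2-(2,6-dibromo-4-methoxyphenyl)-2-(3,5-dimethoxyphenyl)-1-(4-methoxyphenyl)ethan-1-ol | COc1cc(Br)c(c(Br)c1)[C@H](c1cc(OC)cc(OC)c1)[C@@H](c1ccc(OC)cc1)O | intermediate
12 | (2S,3S)-4-bromo-3-(3,5-dimethoxyphenyl)-6-methoxy-2-(4-methoxyphenyl)-2,3-dihydro-1-benzofuran | Brc1cc(OC)cc2c1[C@H](c1cc(OC)cc(OC)c1)[C@@H](c1ccc(OC)cc1)O2 | intermediate
13 | 3-bromo-4-fluorobenzaldehyde | O=Cc1ccc(F)c(Br)c1 | starting material
14 | 2-(3-bromo-4-fluorophenyl)-1,3-dioxolane | Fc1ccc(cc1Br)C1OCCO1 | intermediate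
15 | 4'-methoxyacetophenone | COc1ccc(C(C)=O)cc1 | starting material
16 | 2-[5-(1,3-dioxolan-2-yl)-2-fluorophenyl]-1-(4-methoxyphenyl)ethan-1-one | COc1ccc(C(=O)Cc2cc(C3OCCO3)ccc2F)cc1 | intermediate
17 | 2-(DHB-2-yl)-2-[5-(1,3-dioxolan-2-yl)-2-fluorophenyl]-1-(4-methoxyphenyl)ethan-1-one, both C2 epimers | COc1ccc(C(=O)C(c2cc(C3OCCO3)ccc2F)c2cc(OC)cc3c2[C@H](c2cc(OC)cc(OC)c2)[C@@H](c2ccc(OC)cc2)O3)cc1 | intermediate
18 | (1S,2S)-2-(DHB-2-yl)-2-[5-(1,3-dioxolan-2-yl)-2-fluorophenyl]-1-(4-methoxyphenyl)ethan-1-ol | COc1ccc([C@@H](O)[C@H](c2cc(C3OCCO3)ccc2F)c2cc(OC)cc3c2[C@H](c2cc(OC)cc(OC)c2)[C@@H](c2ccc(OC)cc2)O3)cc1 | intermediate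
19 | (1S,2S)-2-(DHB-2-yl)-2-(2-fluoro-5-formylphenyl)-1-(4-methoxyphenyl)ethan-1-ol | COc1ccc([C@@H](O)[C@H](c2cc(C=O)ccc2F)c2cc(OC)cc3c2[C@H](c2cc(OC)cc(OC)c2)[C@@H](c2ccc(OC)cc2)O3)cc1 | intermediate
20 | (2S,3S)-3-(DHB-2-yl)-2-(4-methoxyphenyl)-2,3-dihydro-1-benzofuran-5-carbaldehyde | COc1ccc([C@H]2Oc3ccc(C=O)cc3[C@@H]2c2cc(OC)cc3c2[C@H](c2cc(OC)cc(OC)c2)[C@@H](c2ccc(OC)cc2)O3)cc1 | intermediate
21 | diethyl 3,5-dimethoxybenzylphosphonate | CCOP(=O)(Cc1cc(OC)cc(OC)c1)OCC | starting material
22 | (2S,3S)-5-[(E)-2-(3,5-dimethoxyphenyl)ethenyl]-3-(DHB-2-yl)-2-(4-methoxyphenyl)-2,3-dihydro-1-benzofuran (heptamethyl ether of the target) | COc1ccc([C@H]2Oc3ccc(/C=C/c4cc(OC)cc(OC)c4)cc3[C@@H]2c2cc(OC)cc3c2[C@H](c2cc(OC)cc(OC)c2)[C@@H](c2ccc(OC)cc2)O3)cc1 | intermediate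
23 | trans-diptoindonesin B, 5-[(E)-2-{(2S,3S)-3-[(2S,3S)-3-(3,5-dihydroxyphenyl)-6-hydroxy-2-(4-hydroxyphenyl)-2,3-dihydro-1-benzofuran-4-yl]-2-(4-hydroxyphenyl)-2,3-dihydro-1-benzofuran-5-yl}ethenyl]benzene-1,3-diol | Oc1ccc([C@H]2Oc3ccc(/C=C/c4cc(O)cc(O)c4)cc3[C@@H]2c2cc(O)cc3c2[C@H](c2cc(O)cc(O)c2)[C@@H](c2ccc(O)cc2)O3)cc1 | target

Total step count: 15. Longest linear sequence: 13 steps (steps 1–7, then 10–15).

Steps most likely to fail

Step 13 (key step). Hydride transfer from the C2 alkoxide to a formyl group, or retro-addition of the alkoxide with loss of 4-methoxybenzaldehyde, may compete with ring closure. The fallback sets out from 19 and exchanges the formyl group for a nitrile, which is also para to C7a but cannot accept hydride under these conditions. Ph2P(O)ONH2 in toluene at 85 °C should give the fluoro nitrile alcohol F1. KOtBu in THF then closes the ring by the same substitution to the 5-cyano dihydrobenzofuran F2. Reduction with iBu2AlH (toluene, −78 °C, mild aqueous acid work-up) comes back to the route at 20.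

Step 11. The dynamic resolution may select the wrong C2 epimer. Steric and polar preferences oppose each other here, and hydride delivery anti to the bulkier DHB-2 aryl, in place of anti to the fluoroaryl ring, would drain the 2R epimer. The fallback sets out from 17 with the enantiomeric catalyst RuCl[(R,R)-TsDPEN](p-cymene), for which that steric preference leads to the (1R,2S) alcohol F3, correct at the diaryl carbon. PPTS hydrolysis gives the hydroxy aldehyde F4, and KOtBu closes the cis-dihydrobenzofuran aldehyde F5. CF3CO2H in CH2Cl2 at 0 °C then equilibrates C2 to the more stable trans isomer through reversible ionisation of the 4-methoxybenzylic C2–O1 bond, coming back to the route at 20.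

Step 15. Exhaustive Lewis-acid demethylation may open the benzylic C–O bonds of the two dihydrobenzofurans and cause acid-mediated addition to, or cyclisation onto, the electron-rich stilbene. The fallback sets out from 20 and demethylates before the alkene exists. BBr3 gives the pentaphenol aldehyde F6, and TBSCl/imidazole in DMF gives the penta-silyl ether aldehyde F7. Olefination with diethyl 3,5-bis(tert-butyldimethylsilyloxy)benzylphosphonate (NaH, THF, 0 °C) gives the hepta-silyl E-stilbene F8. Bu4NF buffered with AcOH in THF at 0 °C removes the silyl groups without acid and comes back to the route at 23.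

Further compounds
F1 | step 13 | (1S,2S)-2-(5-cyano-2-fluorophenyl)-2-(DHB-2-yl)-1-(4-methoxyphenyl)ethan-1-ol | COc1ccc([C@@H](O)[C@H](c2cc(C#N)ccc2F)c2cc(OC)cc3c2[C@H](c2cc(OC)cc(OC)c2)[C@@H](c2ccc(OC)cc2)O3)cc1
F2 | step 13 | (2S,3S)-3-(DHB-2-yl)-2-(4-methoxyphenyl)-2,3-dihydro-1-benzofuran-5-carbonitrile | COc1ccc([C@H]2Oc3ccc(C#N)cc3[C@@H]2c2cc(OC)cc3c2[C@H](c2cc(OC)cc(OC)c2)[C@@H](c2ccc(OC)cc2)O3)cc1
F3 | step 11 | (1R,2S)-2-(DHB-2-yl)-2-[5-(1,3-dioxolan-2-yl)-2-fluorophenyl]-1-(4-methoxyphenyl)ethan-1-ol | COc1ccc([C@H](O)[C@H](c2cc(C3OCCO3)ccc2F)c2cc(OC)cc3c2[C@H](c2cc(OC)cc(OC)c2)[C@@H](c2ccc(OC)cc2)O3)cc1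
F4 | step 11 | (1R,2S)-2-(DHB-2-yl)-2-(2-fluoro-5-formylphenyl)-1-(4-methoxyphenyl)ethan-1-ol | COc1ccc([C@H](O)[C@H](c2cc(C=O)ccc2F)c2cc(OC)cc3c2[C@H](c2cc(OC)cc(OC)c2)[C@@H](c2ccc(OC)cc2)O3)cc1
F5 | step 11 | (2R,3S)-3-(DHB-2-yl)-2-(4-methoxyphenyl)-2,3-dihydro-1-benzofuran-5-carbaldehyde (2,3-cis) | COc1ccc([C@@H]2Oc3ccc(C=O)cc3[C@@H]2c2cc(OC)cc3c2[C@H](c2cc(OC)cc(OC)c2)[C@@H](c2ccc(OC)cc2)O3)cc1
F6 | step 15 | (2S,3S)-3-[(2S,3S)-3-(3,5-dihydroxyphenyl)-6-hydroxy-2-(4-hydroxyphenyl)-2,3-dihydro-1-benzofuran-4-yl]-2-(4-hydroxyphenyl)-2,3-dihydro-1-benzofuran-5-carbaldehyde | Oc1ccc([C@H]2Oc3ccc(C=O)cc3[C@@H]2c2cc(O)cc3c2[C@H](c2cc(O)cc(O)c2)[C@@H](c2ccc(O)cc2)O3)cc1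
F7 | step 15 | penta-O-(tert-butyldimethylsilyl) ether of F6 | CC(C)(C)[Si](C)(C)Oc1ccc([C@H]2Oc3ccc(C=O)cc3[C@@H]2c2cc(O[Si](C)(C)C(C)(C)C)cc3c2[C@H](c2cc(O[Si](C)(C)C(C)(C)C)cc(O[Si](C)(C)C(C)(C)C)c2)[C@@H](c2ccc(O[Si](C)(C)C(C)(C)C)cc2)O3)cc1
F8 | step 15 | hepta-O-(tert-butyldimethylsilyl) ether of 23 | CC(C)(C)[Si](C)(C)Oc1ccc([C@H]2Oc3ccc(/C=C/c4cc(O[Si](C)(C)C(C)(C)C)cc(O[Si](C)(C)C(C)(C)C)c4)cc3[C@@H]2c2cc(O[Si](C)(C)C(C)(C)C)cc3c2[C@H](c2cc(O[Si](C)(C)C(C)(C)C)cc(O[Si](C)(C)C(C)(C)C)c2)[C@@H](c2ccc(O[Si](C)(C)C(C)(C)C)cc2)O3)cc1
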